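## Retrosynthetic overview

1. Target ⇐ epoxy-tetrol by double angeloylation at O6/O10 (the C2/C4 syn-diol masked in the flask as a phenylboronate); epoxy-tetrol ⇐ 2-silyloxy-dauc-8-ene-6,10-dione by two hydroxyl-directed ketone reductions (C6, then C10) and a hydroxyl-directed epoxidation.
2. Seven-membered ring (formed last) ⇐ cis-bicyclo[3.3.0]octane-6,8-dione + propyne by a two-carbon ring expansion (alkyne insertion into a C(=O)–CH2 bond).
3. Cyclopentane C1–C5 (formed second) ⇐ 2,2-disubstituted 4,4-dimethoxycyclopentanone by intramolecular vinylogous aldol (C5 onto the C4 isopropyl ketone), which sets C4 and C5.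
4. First ring (the cyclopentanone that is later enlarged) ⇐ 1-alkenylcyclobutanol by Shi epoxidation and semipinacol ring expansion, which sets C1 and C2.
5. Alkenylcyclobutanol ⇐ 3,3-dimethoxycyclobutanone + ethynylmagnesium bromide, then MeMgBr/CuI carbomagnesiation trapped with 2-isopropyloxirane.

Assumption: protecting-group atoms are not counted towards starting-material size, so commercial 3,3-dimethoxycyclobutan-1-one (the mono dimethyl ketal of cyclobutane-1,3-dione, six skeletal heavy atoms) is an allowed starting material.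

Numbering and descriptors: daucane numbering as in the target (C1 quaternary C–Me, C2 CHOH, C4 C(OH)iPr, C5 ring-fusion CH, C6 and C10 CHO-acyl, C8 C–Me). β is the face carrying the C1 methyl and H5; α is the opposite face. Absolute configurations are those of the SMILES.

## Route

Step 1
Reactants: 1 3,3-dimethoxycyclobutan-1-one; 2 ethynylmagnesium bromide
Product: 3 1-ethynyl-3,3-dimethoxycyclobutan-1-ol
Conditions: HC≡CMgBr (1.3 equiv), THF, −78 → 0 °C; aq. NH4Cl
Reagents that add atoms: none
Why: Grignard 1,2-addition of the acetylide to the strained ketone, with the ketal inert and no stereocentre formed.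

Step 2
Reactants: 3 1-ethynyl-3,3-dimethoxycyclobutan-1-ol; 4 methylmagnesium bromide; 5 (±)-2-(propan-2-yl)oxirane
Product: 7 (Z)-1-(5-hydroxy-6-methylhept-2-en-2-yl)-3,3-dimethoxycyclobutan-1-ol, via alkenylmagnesium bromide 6 (not isolated)
Conditions: MeMgBr (3 equiv), CuI (15 mol %), THF–toluene, 0 → 60 °C; then 5 (2 equiv), −20 °C → rt; aq. NH4Cl
Reagents that add atoms: none
Why: Copper-catalysed anti-carbomagnesiation of the propargylic alkoxide (Duboudin–Jousseaume) puts Me on the internal carbon and the alkoxide-chelated Mg cis to the carbinol carbon, and the alkenyl Grignard then opens the epoxide at CH2 with retention, fixing the (Z)-trisubstituted alkene.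

Step 3
Reactants: 7 (Z)-1-(5-hydroxy-6-methylhept-2-en-2-yl)-3,3-dimethoxycyclobutan-1-ol
Product: 8 (Z)-6-(1-hydroxy-3,3-dimethoxycyclobutyl)-2-methylhept-5-en-3-one
Conditions: Dess–Martin periodinane (1.2 equiv), pyridine, CH2Cl2, 0 °C
Reagents that add atoms: none
Why: Dess–Martin oxidation takes only the secondary alcohol (the tertiary cyclobutanol cannot be oxidised) and removes the racemic carbinol centre.

Step 4
Reactants: 8 (Z)-6-(1-hydroxy-3,3-dimethoxycyclobutyl)-2-methylhept-5-en-3-one
Product: 10 (2R)-2-[(1S)-1-hydroxy-4-methyl-3-oxopentyl]-4,4-dimethoxy-2-methylcyclopentan-1-one, via (2S,3S)-epoxy alcohol 9 (not isolated)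
Conditions: 1,2:4,5-di-O-isopropylidene-β-L-erythro-2,3-hexodiulo-2,6-pyranose (ent-Shi ketone, 1.0 equiv), KHSO5 (as 2KHSO5·KHSO4·K2SO4), NaHCO3, Bu4NHSO4, MeCN–CH2(OMe)2–aq. Na2EDTA, 0 °C; extract; then ZnBr2 (10 mol %), CH2Cl2, −20 °C
Reagents that add atoms: potassium peroxymonosulfate, [K+].[O-]S(=O)(=O)OO
Why: Shi epoxidation (spiro transition state, the L-fructose-derived ketone giving the (2S,3S)-epoxide) followed by a Lewis-acid semipinacol ring expansion in which a cyclobutane C–C bond migrates anti to the breaking tertiary C–O bond (inversion at C1, retention at C2, the two ring CH2 groups being equivalent), which sets the quaternary C1 and the C2 carbinol.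

Step 5
Reactants: 10 (2R)-2-[(1S)-1-hydroxy-4-methyl-3-oxopentyl]-4,4-dimethoxy-2-methylcyclopentan-1-one
Product: 11 (2R)-2-[(1S)-1-(tert-butyldimethylsilyloxy)-4-methyl-3-oxopentyl]-4,4-dimethoxy-2-methylcyclopentan-1-one
Conditions: TBSOTf (1.3 equiv), 2,6-lutidine, CH2Cl2, −78 °C
Reagents that add atoms: tert-butyldimethylsilyl trifluoromethanesulfonate, CC(C)(C)[Si](C)(C)OS(=O)(=O)C(F)(F)F
Why: Silyl-triflate silylation of the hindered secondary alcohol blocks retro-aldol and keeps O2 from directing the first ketone reduction later.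

Step 6
Reactants: 11 (2R)-2-[(1S)-1-(tert-butyldimethylsilyloxy)-4-methyl-3-oxopentyl]-4,4-dimethoxy-2-methylcyclopentan-1-one
Product: 14 (1R,2S,4S,5S)-2-(tert-butyldimethylsilyloxy)-4-hydroxy-1-methyl-4-(propan-2-yl)bicyclo[3.3.0]octane-6,8-dione, via vinylogous ester 12 (not isolated), via bicyclic aldol adduct 13 (not isolated)
Conditions: LiN(iPr)2 (2.5 equiv), THF, −78 → −20 °C; then 1 M HCl, THF, 0 °C → rt
Reagents that add atoms: water, O
Why: E1cB loss of methoxide gives the 3-methoxycyclopentenone, whose only enolisable ring position is the γ-carbon C5 (α′ is quaternary), and the intramolecular vinylogous aldol onto the isopropyl ketone closes the cyclopentane with the only strain-free (cis) fusion and, under reversible conditions, the isopropyl group exo (4α-OH), before acid hydrolyses the enol ether to the 1,3-dione.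

Step 7
Reactants: 14 (1R,2S,4S,5S)-2-(tert-butyldimethylsilyloxy)-4-hydroxy-1-methyl-4-(propan-2-yl)bicyclo[3.3.0]octane-6,8-dione; 15 propyne
Product: 16 2α-(tert-butyldimethylsilyloxy)-4α-hydroxydauc-8-ene-6,10-dione
Conditions: [ReBr(CO)3(thf)]2 (5 mol %), benzyl isocyanide (10 mol %), propyne (5 equiv), toluene, sealed tube, 80 °C
Reagents that add atoms: none
Why: Proposed new method: rhenium-catalysed formal insertion of a terminal alkyne into the C(=O)–CH2 bond of a cyclic 1,3-diketone (two-carbon ring expansion), in which the rhenium diketonate adds its central carbon C7 to the internal carbon of coordinated propyne, the alkenylrhenium adds to the adjacent ring carbonyl to give a cyclobutenolate, and retro-aldol cleavage of the strained bicycle releases the 3-methylcyclohept-2-ene-1,5-dione, both insertion modes (towards C10 or C6) converging on the same vinylogous diketone with no stereocentre touched; the closest known reaction is the [ReBr(CO)3(thf)]2-catalysed insertion of terminal alkynes into the C–C bond of cyclic β-keto esters (Kuninobu–Takai ring expansion), not yet shown for 1,3-diketones.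

Step 8
Reactants: 16 2α-(tert-butyldimethylsilyloxy)-4α-hydroxydauc-8-ene-6,10-dione
Product: 17 2α-(tert-butyldimethylsilyloxy)-4α,6β-dihydroxydauc-8-en-10-one
Conditions: Me4NBH(OAc)3 (5 equiv), MeCN–AcOH (1:1), −30 °C
Reagents that add atoms: none
Why: Evans–Saksena hydroxyl-directed reduction, in which the enone tautomers equilibrate and only the saturated C6 carbonyl of the C8=C9–C10=O tautomer lies β to the free C4 hydroxyl, which delivers hydride to the α-face (1,3-anti, 6β-OH) while C10, with its β-oxygen silylated, is untouched, so the enone is locked next to C10.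

Step 9
Reactants: 17 2α-(tert-butyldimethylsilyloxy)-4α,6β-dihydroxydauc-8-en-10-one
Product: 18 2α,4α,6β-trihydroxydauc-8-en-10-one
Conditions: HF·pyridine, pyridine, THF, 0 °C → rt
Reagents that add atoms: none
Why: Buffered fluoride desilylation frees O2 without base-induced retro-aldol.

Step 10
Reactants: 18 2α,4α,6β-trihydroxydauc-8-en-10-one
Product: 19 dauc-8-ene-2α,4α,6β,10β-tetrol
Conditions: Me4NBH(OAc)3 (5 equiv), MeCN–AcOH (1:1), −20 → 0 °C
Reagents that add atoms: none
Why: Second Evans–Saksena reduction, the C2 hydroxyl on the concave face delivering hydride 1,2 to the α-face of the enone carbonyl to give the 10β allylic alcohol (1,3-anti).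

Step 11
Reactants: 19 dauc-8-ene-2α,4α,6β,10β-tetrol
Product: 20 8β,9β-epoxydaucane-2α,4α,6β,10β-tetrol
Conditions: VO(acac)2 (5 mol %), t-BuOOH (1.5 equiv, decane), CH2Cl2, 0 °C
Reagents that add atoms: tert-butyl hydroperoxide, CC(C)(C)OO
Why: Vanadium-catalysed hydroxyl-directed epoxidation delivers oxygen syn to the allylic 10β-OH (reinforced by the homoallylic 6β-OH), giving the β-epoxide.

Step 12
Reactants: 20 8β,9β-epoxydaucane-2α,4α,6β,10β-tetrol; 21 angelic acid
Product: 24 (1R,2S,4S,5R,6R,8S,9R,10R)-8,9-epoxy-2,4-dihydroxydaucane-6,10-diyl bis[(2Z)-2-methylbut-2-enoate], via phenylboronate 22 (not isolated), via bis-angelate boronate 23 (not isolated)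
Conditions: PhB(OH)2 (1.05 equiv), 4 Å MS, toluene, rt; then 21 (5 equiv), 2,4,6-Cl3C6H2COCl (5 equiv), Et3N, toluene, 75 °C; then pinacol, rt
Reagents that add atoms: phenylboronic acid, OB(O)c1ccccc1 (boron and phenyl are present in 22 and 23 only)
Why: The only two hydroxyls that can reach a common boron (the syn-1,3 pair O2/O4 on the concave face) are tied up as a cyclic boronate, Yamaguchi-type mixed-anhydride acylation without nucleophilic catalyst esterifies the two exo secondary alcohols without Z-to-E isomerisation, and pinacol transesterification frees the diol.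

## Compound list

1 | 3,3-dimethoxycyclobutan-1-one | COC1(OC)CC(=O)C1 | starting material
2 | ethynylmagnesium bromide | C#C[Mg]Br | starting material
3 | 1-ethynyl-3,3-dimethoxycyclobutan-1-ol | C#CC1(O)CC(OC)(OC)C1 | intermediate
4 | methylmagnesium bromide | C[Mg]Br | starting material
5 | (±)-2-(propan-2-yl)oxirane | CC(C)C1CO1 | starting material
6 | bromomagnesium alkoxide of (Z)-1-(1-bromomagnesioprop-1-en-2-yl)-3,3-dimethoxycyclobutan-1-ol (Mg cis to the ring carbon) | C/C(=C/[Mg]Br)C1(O[Mg]Br)CC(OC)(OC)C1 | intermediate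
7 | (Z)-1-(5-hydroxy-6-methylhept-2-en-2-yl)-3,3-dimethoxycyclobutan-1-ol (racemic at the carbinol CH) | C/C(=C/CC(O)C(C)C)C1(O)CC(OC)(OC)C1 | intermediate
8 | (Z)-6-(1-hydroxy-3,3-dimethoxycyclobutyl)-2-methylhept-5-en-3-one | C/C(=C/CC(=O)C(C)C)C1(O)CC(OC)(OC)C1 | intermediate
9 | 1-[(2S,3S)-2-methyl-3-(3-methyl-2-oxobutyl)oxiran-2-yl]-3,3-dimethoxycyclobutan-1-ol | CC(C)C(=O)C[C@@H]1O[C@]1(C)C2(O)CC(OC)(OC)C2 | intermediate
10 | (2R)-2-[(1S)-1-hydroxy-4-methyl-3-oxopentyl]-4,4-dimethoxy-2-methylcyclopentan-1-one | CC(C)C(=O)C[C@H](O)[C@@]1(C)CC(OC)(OC)CC1=O | intermediate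
11 | (2R)-2-[(1S)-1-(tert-butyldimethylsilyloxy)-4-methyl-3-oxopentyl]-4,4-dimethoxy-2-methylcyclopentan-1-one | CC(C)C(=O)C[C@H](O[Si](C)(C)C(C)(C)C)[C@@]1(C)CC(OC)(OC)CC1=O | intermediate
12 | (5R)-5-[(1S)-1-(tert-butyldimethylsilyloxy)-4-methyl-3-oxopentyl]-3-methoxy-5-methylcyclopent-2-en-1-one | CC(C)C(=O)C[C@H](O[Si](C)(C)C(C)(C)C)[C@@]1(C)CC(OC)=CC1=O | intermediate
13 | (1R,2S,4S,5S)-2-(tert-butyldimethylsilyloxy)-4-hydroxy-6-methoxy-1-methyl-4-(propan-2-yl)bicyclo[3.3.0]oct-6-en-8-one (cis-fused) | CC(C)[C@@]1(O)C[C@H](O[Si](C)(C)C(C)(C)C)[C@]2(C)C(=O)C=C(OC)[C@H]12 | intermediate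
14 | (1R,2S,4S,5S)-2-(tert-butyldimethylsilyloxy)-4-hydroxy-1-methyl-4-(propan-2-yl)bicyclo[3.3.0]octane-6,8-dione (cis-fused, largely enolised) | CC(C)[C@@]1(O)C[C@H](O[Si](C)(C)C(C)(C)C)[C@]2(C)C(=O)CC(=O)[C@H]12 | intermediate
15 | propyne | CC#C | starting material
16 | 2α-(tert-butyldimethylsilyloxy)-4α-hydroxydauc-8-ene-6,10-dione (1β-Me, 5β-H, 4β-iPr; drawn as the C8=C9–C10=O tautomer) | O=C1CC(C)=CC(=O)[C@@]2(C)[C@@H](O[Si](C)(C)C(C)(C)C)C[C@](O)(C(C)C)[C@@H]12 | intermediate
17 | 2α-(tert-butyldimethylsilyloxy)-4α,6β-dihydroxydauc-8-en-10-one | O[C@@H]1CC(C)=CC(=O)[C@@]2(C)[C@@H](O[Si](C)(C)C(C)(C)C)C[C@](O)(C(C)C)[C@@H]12 | intermediate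
18 | 2α,4α,6β-trihydroxydauc-8-en-10-one | O[C@@H]1CC(C)=CC(=O)[C@@]2(C)[C@@H](O)C[C@](O)(C(C)C)[C@@H]12 | intermediate
19 | dauc-8-ene-2α,4α,6β,10β-tetrol | O[C@@H]1CC(C)=C[C@H](O)[C@@]2(C)[C@@H](O)C[C@](O)(C(C)C)[C@@H]12 | intermediate
20 | 8β,9β-epoxydaucane-2α,4α,6β,10β-tetrol | O[C@@H]1C[C@]2(C)O[C@@H]2[C@H](O)[C@@]2(C)[C@@H](O)C[C@](O)(C(C)C)[C@@H]12 | intermediate
21 | angelic acid, (2Z)-2-methylbut-2-enoic acid | C/C=C(/C)C(=O)O | starting material
22 | 2,4-O-(phenylboranediyl) derivative of 20 | O[C@@H]1C[C@]2(C)O[C@@H]2[C@H](O)[C@@]2(C)[C@@H]3C[C@](OB(c4ccccc4)O3)(C(C)C)[C@@H]12 | intermediate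
23 | 6,10-di-O-angeloyl-2,4-O-(phenylboranediyl) derivative of 20 | C/C=C(/C)C(=O)O[C@@H]1C[C@]2(C)O[C@@H]2[C@H](OC(=O)/C(C)=C\C)[C@@]2(C)[C@@H]3C[C@](OB(c4ccccc4)O3)(C(C)C)[C@@H]12 | intermediate
24 | (1R,2S,4S,5R,6R,8S,9R,10R)-8,9-epoxy-2,4-dihydroxydaucane-6,10-diyl bis[(2Z)-2-methylbut-2-enoate] (CNP0265715.2) | C/C=C(/C)C(=O)O[C@@H]1C[C@]2(C)O[C@@H]2[C@H](OC(=O)/C(C)=C\C)[C@@]2(C)[C@@H](O)C[C@](O)(C(C)C)[C@@H]12 | target

## Step count and risk

Total steps: 12. Longest linear sequence: 12 steps (1 to 24).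

The three steps most likely to fail:

Step 6 (vinylogous aldol; competing enolisation of the side-chain ketone and α- versus γ-attack). The fallback sets out from 11 and comes back to the route at 14. It replaces the lithium dienolate by a Lewis-acid vinylogous Mukaiyama aldol. TMSOTf (2.2 equiv) and Et3N in CH2Cl2 (−78 → 0 °C) turn the β-keto ketal into the methyl vinylogous ester and then into the cross-conjugated diene (5R)-5-[(1S)-1-(tert-butyldimethylsilyloxy)-4-methyl-3-oxopentyl]-3-methoxy-5-methyl-1-(trimethylsilyloxy)cyclopenta-1,3-diene F1. TiCl4 (CH2Cl2, −78 °C) then closes the cyclopentane by attack of the diene terminus C5 on the activated isopropyl ketone, and aqueous HCl work-up hydrolyses the enol ether to give 14.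

Step 7 (the proposed new ring expansion; possible simple C-alkenylation without C–C cleavage). The fallback uses known chemistry, sets out from 14 and comes back at 16. It is a de Mayo sequence: irradiation (350 nm, Pyrex, CH2Cl2, −40 °C) of the enol of 14 with allene gives, by head-to-head enone–allene [2+2] photocycloaddition, the methylenecyclobutanol photoadduct F2. On warming this undergoes retro-aldol cleavage to 2α-(tert-butyldimethylsilyloxy)-4α-hydroxydauc-8(14)-ene-6,10-dione F3. A catalytic amount of 1,8-diazabicyclo[5.4.0]undec-7-ene then moves the exocyclic double bond into conjugation to give 16.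

Step 12 (two hindered alcohols; angelate-to-tiglate isomerisation). The fallback sets out from 20 and comes back at 24. After the same boronate masking (22), O6 and O10 are esterified with 2-(diphenoxyphosphoryl)propanoic acid (N,N′-diisopropylcarbodiimide, 4-dimethylaminopyridine, CH2Cl2) to give the 6,10-bis[2-(diphenoxyphosphoryl)propanoate] of 22 F4. The (Z)-2-methylbut-2-enoates are then built on the molecule by Ando olefination with acetaldehyde (NaH, THF, −78 °C), which gives 23, and pinacol releases 24.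

Further compounds

F1 | step 6 | (5R)-5-[(1S)-1-(tert-butyldimethylsilyloxy)-4-methyl-3-oxopentyl]-3-methoxy-5-methyl-1-(trimethylsilyloxy)cyclopenta-1,3-diene | CC(C)C(=O)C[C@H](O[Si](C)(C)C(C)(C)C)[C@@]1(C)C=C(OC)C=C1O[Si](C)(C)C
F2 | step 7 | methylenecyclobutanol photoadduct of the enol of 14 with allene (allene central carbon on C7, CH2 on the carbinol carbon; the two new ring-fusion centres form as a mixture) | C=C1CC2(O)C1C(=O)[C@@H]1[C@@](O)(C(C)C)C[C@H](O[Si](C)(C)C(C)(C)C)[C@]21C
F3 | step 7 | 2α-(tert-butyldimethylsilyloxy)-4α-hydroxydauc-8(14)-ene-6,10-dione | O=C1CC(=C)CC(=O)[C@@]2(C)[C@@H](O[Si](C)(C)C(C)(C)C)C[C@](O)(C(C)C)[C@@H]12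
F4 | step 12 | 6,10-bis-O-[2-(diphenoxyphosphoryl)propanoyl]-2,4-O-(phenylboranediyl) derivative of 20 (mixture at the two phosphonate α-carbons) | CC(P(=O)(Oc1ccccc1)Oc1ccccc1)C(=O)O[C@@H]1C[C@]2(C)O[C@@H]2[C@H](OC(=O)C(C)P(=O)(Oc5ccccc5)Oc5ccccc5)[C@@]2(C)[C@@H]3C[C@](OB(c4ccccc4)O3)(C(C)C)[C@@H]12
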